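The data are calculated from invented constants; scatter was added.

The product I want is the complex with one exchanged, and the figure that counts is its selectivity: [complex with one exchanged]/([complex with one exchanged] + [complex with two exchanged]) at the end.

| setting | Tuesday's | Thursday's | Monday's | Friday's | autumn | noon | dawn | midnight |
|---|---|---|---|---|---|---|---|---|
| starting complex | 12 mM | 6 mM | 24 mM | 12 mM | 12 mM | 12 mM (fed, over 2.0 h) | 12 mM | 12 mM |
| incoming ligand | 1.2 equiv | 1.2 equiv | 1.2 equiv | 1.8 equiv | 1.20 equiv (fed, over 2.0 h) | 1.20 equiv | 1.20 equiv (in portions, 3, over 2.0 h) | 1.20 equiv |
| remark | run made earlier | run made earlier | run made earlier | run made earlier | all else is in the flask from the start; the feed brings no volume worth counting | all else is in the flask from the start; the feed brings no volume worth counting | first portion at the start, last at 2.0 h | everything together at the start |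
| time |  |  |  |  | 3.0 h | 3.0 h | 3.0 h | 3.0 h |

- Tuesday's (time / h: complex with one exchanged / %, complex with two exchanged / %): 0.250: 17.9, 4.0; 0.500: 23.1, 10.5; 1.33: 16.6, 24.8; 3.00: 8.3, 34.2
- Thursday's (time / h: complex with one exchanged / %, complex with two exchanged / %): 0.250: 12.2, 0.8; 0.500: 19.0, 3.9; 1.33: 23.4, 14.3; 3.00: 15.4, 26.3
- Monday's (time / h: complex with one exchanged / %, complex with two exchanged / %): 0.833: 14.0, 27.7; 1.50: 8.0, 34.8; 2.50: 6.2, 37.8; 3.00: 5.8, 38.3
- Friday's (time / h: complex with one exchanged / %, complex with two exchanged / %): 0.833: 20.3, 30.5; 1.50: 12.3, 42.9; 2.50: 8.8, 50.3; 3.00: 6.9, 52.9

(scatter of a reading: 0.3 percentage points)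

- the earlier runs were read with a standard deviation of 0.3 percentage points

- the flask with the highest share of complex with one exchanged in complex with one exchanged plus complex with two exchanged ("all alike" if they lie within 1.5 percentage points) (autumn / noon / dawn / midnight / all alike)
- share of complex with one exchanged in complex with one exchanged plus complex with two exchanged at the end, autumn
- share of complex with one exchanged in complex with one exchanged plus complex with two exchanged at the end, noon
- share of complex with one exchanged in complex with one exchanged plus complex with two exchanged at the end, dawn
- share of complex with one exchanged in complex with one exchanged plus complex with two exchanged at the end, midnight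

I can turn the charge, the equivalents and the dosing. The first is the charge: by hand, if each step takes two partners, the time needed goes as one over the charge, so at equal equivalents equal charge times time should give equal percentages. Two runs can be laid side by side. Monday's run at 1.50 h reads 8.0 % and 34.8 %, close to Tuesday's 8.3 % and 34.2 % at 3.00 h, and both stand at 130 M·s.

The second is the equivalents: by hand, more incoming ligand should carry more product on to two exchanged. Friday's run at 1.8 equiv ends at 11.5 %, lower than Tuesday's 19.5 %. Autumn, noon, dawn and midnight each hold the equivalents at 1.20 equiv, so this setting stays put.

The third is the dosing: by hand, late addition shortens the time the material spends in the flask. A steady feed over 2.0 h and 3 evenly spaced portions both give a mean stay of 2.00 h. So I carry the exposure, the charge times the mean stay of the fed reagent, which is 86.4 M·s for the dosed flasks. Midnight repeats Tuesday's recipe, so I expect 19.5 % there. Monday's reading at 0.833 h, with exposure 72.0 M·s, shows 33.6 %. A straight line from there to Tuesday's end gives about 30.1 % for the dosed flasks, and that one value for autumn, noon and dawn does not rank them.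

The forecast does rank them, naming dawn at 31 %, with autumn 29.5 %, noon 26.5 % and midnight 19.5 %, on the ground that “Late ligand keeps the system further from equilibrium, so M stays higher”, M being its letter for the complex with one exchanged. The flasks give dawn at 34.6 %, autumn 32.1 %, noon 28.2 % and midnight 20.0 %.

    starting complex + complex with one exchanged → side product (k = 38.0 L mol⁻¹ h⁻¹)
    starting complex + incoming ligand ⇌ leaving ligand + complex with one exchanged (K = 0.760, k = 92.0 L mol⁻¹ h⁻¹)
    complex with one exchanged + incoming ligand ⇌ leaving ligand + complex with two exchanged (K = 43.0, k = 120 L mol⁻¹ h⁻¹)

My line at 86.4 M·s falls between noon's and autumn's values and below dawn's. On a second flask, midnight's recipe with 7.2 mM of starting complex has exposure 77.8 M·s; the line gives 32.2 %, and that flask gives 31.8 %. Dawn and midnight have not come to rest at 3.0 h. At 30.0 h the exposures are 1250 M·s for dawn and 1300 M·s for midnight, and dawn's share has fallen to 7.59 %, midnight's to 7.77 %.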